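The cis-fused γ-lactone (O1–C2–C3–C3a–C7a, benzofuran numbering) on the cyclohexenone is read as the Baeyer–Villiger image of a cyclobutanone sharing the C3a–C7a bond. The route rests on an intramolecular [2+2] cycloaddition of a chiral keteniminium ion with the 1,1-disubstituted alkene that carries the farnesyl chain. One operation joins C3 to C2 and C7a to C3a, closing the carbocycle and the four-membered ring and setting quaternary C3a and C7a together. The precursor is an open-chain ketal amide of trans-2,5-dimethylpyrrolidine with no ring of the target. Ring strain then drives regioselective insertion of O1 between C2 and C7a, and dehydrogenation installs the C6–C7 enone.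

Key step: step 6

Remark on the chemistry: induction by the auxiliary in step 6 is expected from a steric model of the keteniminium ion (ring closure on the face of the α-carbon away from the flanking methyl group); the enantiomer of the amine that gives the drawn ring-fusion configuration is used in the sequence.

Step 1
Reactants: 1 (2-bromoprop-2-en-1-yl)trimethylsilane; 2 (2E,6E)-farnesyl bromide
Product: 4 allylsilane trimethyl[(4E,8E)-5,9,13-trimethyl-2-methylidenetetradeca-4,8,12-trien-1-yl]silane, via alkenylmagnesium bromide 3 (not isolated)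
Conditions: Mg, THF, 40 °C; then 2, Li2CuCl4 (3 mol %), THF, −20 → 0 °C
Reagents that add atoms: none
Why: Magnesium inserts into the vinylic C–Br bond and the alkenyl Grignard reagent 3 should undergo Cu-catalysed SN2 cross-coupling with the primary allylic bromide 2, which keeps the E,E geometry and creates no stereocentre.

Step 2
Reactants: 4 allylsilane; 5 methyl 5-chloro-5-oxopentanoate
Product: 6 keto ester methyl (9E,13E)-10,14,18-trimethyl-7-methylidene-5-oxononadeca-9,13,17-trienoate
Conditions: TiCl4 (1.1 equiv), 2,6-di-tert-butyl-4-methylpyridine (0.2 equiv), CH2Cl2, −78 °C; cold aq. NaHCO3 quench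
Reagents that add atoms: none
Why: Hosomi–Sakurai acylation, in which the activated acyl chloride is attacked by the =CH2 terminus of the 2-substituted allylsilane (far more nucleophilic than the trisubstituted alkenes) and loss of the β-silyl group regenerates the 1,1-disubstituted alkene as a β,γ-unsaturated ketone; the hindered pyridine scavenges adventitious HCl and no stereocentre is formed.

Step 3
Reactants: 6 keto ester
Product: 7 ketal ester methyl 4-{2-[(4E,8E)-5,9,13-trimethyl-2-methylidenetetradeca-4,8,12-trien-1-yl]-1,3-dioxolan-2-yl}butanoate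
Conditions: Me3SiOCH2CH2OSiMe3, Me3SiOTf (5 mol %), CH2Cl2, −78 → −20 °C; pyridine quench
Reagents that add atoms: 1,2-bis(trimethylsilyloxy)ethane, C[Si](C)(C)OCCO[Si](C)(C)C
Why: Noyori ketalisation under aprotic conditions at low temperature should convert the ketone into the dioxolane without moving the β,γ-double bond into conjugation and without touching the ester or the triene.

Step 4
Reactants: 7 ketal ester
Product: 8 ketal acid 4-{2-[(4E,8E)-5,9,13-trimethyl-2-methylidenetetradeca-4,8,12-trien-1-yl]-1,3-dioxolan-2-yl}butanoic acid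
Conditions: LiOH·H2O, THF–MeOH–H2O, rt; then dil. HCl to pH 4, 0 °C
Reagents that add atoms: lithium hydroxide, [Li+].[OH-]
Why: Saponification of the methyl ester; the ketal and the skipped polyene are inert to hydroxide, and brief cold acidification to pH 4 should spare the ketal.

Step 5
Reactants: 8 ketal acid; 9 trans-2,5-dimethylpyrrolidine (enantiomer chosen for the configuration of 15)
Product: 11 amide 1-(trans-2,5-dimethylpyrrolidin-1-yl)-4-{2-[(4E,8E)-5,9,13-trimethyl-2-methylidenetetradeca-4,8,12-trien-1-yl]-1,3-dioxolan-2-yl}butan-1-one, via acid chloride 10 (not isolated)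
Conditions: Me2C=C(Cl)NMe2, CH2Cl2, 0 °C → rt; then 9, Et3N, 0 °C → rt
Reagents that add atoms: none
Why: The α-chloroenamine gives the acid chloride under neutral conditions that the ketal tolerates, and N-acylation of the hindered secondary amine 9 gives the tertiary amide, whose two stereocentres come unchanged from 9.

Step 6
Reactants: 11 amide
Product: 15 diketone (1R,6R)-1-[(2E,6E)-3,7,11-trimethyldodeca-2,6,10-trien-1-yl]bicyclo[4.2.0]octane-3,7-dione, via keteniminium triflate 12 (not isolated), via cyclobutaniminium triflate 13 (not isolated), via cyclobutanone ketal 14 (not isolated)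
Conditions: Tf2O (1.2 equiv), 2,4,6-collidine (1.5 equiv), ClCH2CH2Cl (0.01 M), 0 → 80 °C; then 1 M aq. HCl–THF, rt
Reagents that add atoms: water, O
Why: Tf2O O-sulfonylates the amide and collidine removes the α-proton to give keteniminium ion 12; the CH2 terminus of the 1,1-disubstituted alkene attacks its sp carbon while the α-carbon closes onto the fully substituted alkene carbon, an asynchronous polar [2+2] that forms the CH2–C(=N+) bond and the CH–C(quaternary) bond (future C3–C2 and C7a–C3a) in one event and gives cyclobutaniminium ion 13. The closest known reaction type is the intramolecular keteniminium–alkene cycloaddition of ω-alkenyl amides of chiral pyrrolidines (Ghosez cycloaddition), which closes bicyclo[4.2.0] systems where free alkylketenes are sluggish. The six-membered carbocycle is closed by the CH–C(quaternary) bond in a 6-exo-trig sense at the alkene and the four-membered ring by the CH2–C bond in a 4-exo sense at the C=N+ carbon, so the fusion can only be cis. Both stereocentres are created here: their relative configuration follows from the cis fusion and their absolute configuration from the C2-symmetric auxiliary of the appropriate hand, whose methyl group on the alkene side shields one face of the α-carbon so that closure occurs on the other (see remark). The step needs regioselectivity for the fused over the bridged bicycle, secured by positive charge building up on the fully substituted alkene carbon, and chemoselectivity over the three trisubstituted alkenes, secured by ring size because these could only close rings of eight or more atoms; collidine buffers the acid and high dilution suppresses intermolecular capture. Aqueous HCl then hydrolyses 13 to cyclobutanone 14 with release of the auxiliary and cleaves the dioxolane in the same flask to give 15.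

Step 7
Reactants: 15 diketone
Product: 16 keto lactone (3aR,7aR)-3a-[(2E,6E)-3,7,11-trimethyldodeca-2,6,10-trien-1-yl]hexahydro-1-benzofuran-2,5-dione
Conditions: 30% aq. H2O2, NaOH (0.3 equiv), MeOH–THF, 0 °C; then aq. NaH2PO4
Reagents that add atoms: hydrogen peroxide, OO
Why: Baeyer–Villiger oxidation with alkaline hydrogen peroxide, in which only the strained cyclobutanone adds hydroperoxide and the more substituted ring-fusion CH migrates with retention so that oxygen enters between C=O and CH; the nucleophilic oxidant should leave the cyclohexanone and the electron-rich alkenes untouched.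

Step 8
Reactants: 16 keto lactone
Product: 17 target (3aR,7aR)-3a-[(2E,6E)-3,7,11-trimethyldodeca-2,6,10-trien-1-yl]-3,3a,4,7a-tetrahydro-1-benzofuran-2,5-dione
Conditions: IBX (2.5 equiv), DMSO–fluorobenzene, 70 °C
Reagents that add atoms: none
Why: IBX dehydrogenation of the ketone through its enol can give an enone only on the C6–C7 side because C3a is quaternary (which also protects the lactone α-CH2), and the two stereocentres are not touched.

Compound list
1 | (2-bromoprop-2-en-1-yl)trimethylsilane | C[Si](C)(C)CC(Br)=C | starting material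
2 | (2E,6E)-1-bromo-3,7,11-trimethyldodeca-2,6,10-triene (E,E-farnesyl bromide) | CC(C)=CCC/C(C)=C/CC/C(C)=C/CBr | starting material
3 | [3-(trimethylsilyl)prop-1-en-2-yl]magnesium bromide | C[Si](C)(C)CC(=C)[Mg]Br | intermediate
4 | trimethyl[(4E,8E)-5,9,13-trimethyl-2-methylidenetetradeca-4,8,12-trien-1-yl]silane | CC(C)=CCC/C(C)=C/CC/C(C)=C/CC(=C)C[Si](C)(C)C | intermediate
5 | methyl 5-chloro-5-oxopentanoate | COC(=O)CCCC(=O)Cl | starting material
6 | methyl (9E,13E)-10,14,18-trimethyl-7-methylidene-5-oxononadeca-9,13,17-trienoate | CC(C)=CCC/C(C)=C/CC/C(C)=C/CC(=C)CC(=O)CCCC(=O)OC | intermediate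
7 | methyl 4-{2-[(4E,8E)-5,9,13-trimethyl-2-methylidenetetradeca-4,8,12-trien-1-yl]-1,3-dioxolan-2-yl}butanoate | CC(C)=CCC/C(C)=C/CC/C(C)=C/CC(=C)CC1(CCCC(=O)OC)OCCO1 | intermediate
8 | 4-{2-[(4E,8E)-5,9,13-trimethyl-2-methylidenetetradeca-4,8,12-trien-1-yl]-1,3-dioxolan-2-yl}butanoic acid | CC(C)=CCC/C(C)=C/CC/C(C)=C/CC(=C)CC1(CCCC(=O)O)OCCO1 | intermediate
9 | trans-2,5-dimethylpyrrolidine (one enantiomer; hand of the auxiliary not drawn here or in 11–13) | CC1CCC(C)N1 | starting material
10 | 4-{2-[(4E,8E)-5,9,13-trimethyl-2-methylidenetetradeca-4,8,12-trien-1-yl]-1,3-dioxolan-2-yl}butanoyl chloride | CC(C)=CCC/C(C)=C/CC/C(C)=C/CC(=C)CC1(CCCC(=O)Cl)OCCO1 | intermediate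
11 | 1-(trans-2,5-dimethylpyrrolidin-1-yl)-4-{2-[(4E,8E)-5,9,13-trimethyl-2-methylidenetetradeca-4,8,12-trien-1-yl]-1,3-dioxolan-2-yl}butan-1-one | CC(C)=CCC/C(C)=C/CC/C(C)=C/CC(=C)CC1(CCCC(=O)N2C(C)CCC2C)OCCO1 | intermediate
12 | trans-2,5-dimethyl-1-(4-{2-[(4E,8E)-5,9,13-trimethyl-2-methylidenetetradeca-4,8,12-trien-1-yl]-1,3-dioxolan-2-yl}but-1-en-1-ylidene)pyrrolidin-1-ium triflate (keteniminium salt) | CC(C)=CCC/C(C)=C/CC/C(C)=C/CC(=C)CC1(CCC=C=[N+]2C(C)CCC2C)OCCO1.[O-]S(=O)(=O)C(F)(F)F | intermediate
13 | trans-2,5-dimethyl-1-{(1S,6R)-1-[(2E,6E)-farnesyl]spiro[bicyclo[4.2.0]octane-3,2'-[1,3]dioxolan]-7-ylidene}pyrrolidin-1-ium triflate (cis-fused cyclobutaniminium salt) | CC(C)=CCC/C(C)=C/CC/C(C)=C/C[C@]12CC3(OCCO3)CC[C@H]1C(=[N+]4C(C)CCC4C)C2.[O-]S(=O)(=O)C(F)(F)F | intermediate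
14 | (1S,6R)-1-[(2E,6E)-3,7,11-trimethyldodeca-2,6,10-trien-1-yl]spiro[bicyclo[4.2.0]octane-3,2'-[1,3]dioxolan]-7-one (cis-fused cyclobutanone ketal) | CC(C)=CCC/C(C)=C/CC/C(C)=C/C[C@]12CC3(OCCO3)CC[C@H]1C(=O)C2 | intermediate
15 | (1R,6R)-1-[(2E,6E)-3,7,11-trimethyldodeca-2,6,10-trien-1-yl]bicyclo[4.2.0]octane-3,7-dione | CC(C)=CCC/C(C)=C/CC/C(C)=C/C[C@]12CC(=O)CC[C@H]1C(=O)C2 | intermediate
16 | (3aR,7aR)-3a-[(2E,6E)-3,7,11-trimethyldodeca-2,6,10-trien-1-yl]hexahydro-1-benzofuran-2,5-dione | CC(C)=CCC/C(C)=C/CC/C(C)=C/C[C@]12CC(=O)CC[C@H]1OC(=O)C2 | intermediate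
17 | (3aR,7aR)-3a-[(2E,6E)-3,7,11-trimethyldodeca-2,6,10-trien-1-yl]-3,3a,4,7a-tetrahydro-1-benzofuran-2,5-dione | CC(C)=CCC/C(C)=C/CC/C(C)=C/C[C@]12CC(=O)C=C[C@H]1OC(=O)C2 | target

Total step count: 8. Longest linear sequence: 8 steps (1 → 4 → 6 → 7 → 8 → 11 → 15 → 16 → 17).

Steps most likely to fail

Step 6. A ketal oxygen may capture the keteniminium carbon (six-membered oxonium, then ketal fragmentation) faster than the six-ring-forming cycloaddition. A hydride may shift from the doubly allylic CH2 to the developing cationic centre. The auxiliary may discriminate the two faces poorly. Fallback, from keto ester 6 back to diketone 15: ketalisation of 6 with (2R,3R)-2,3-bis(trimethylsilyloxy)butane and Me3SiOTf should give the C2-symmetric chiral ketal ester F1. LiOH saponification gives the ketal acid F2, and the α-chloroenamine converts it into the acid chloride F3. Et3N in refluxing toluene at high dilution dehydrochlorinates F3 to the free ketene F4, which is far less electrophilic toward ether oxygen and undergoes the thermal intramolecular ketene–alkene [2+2]. The fixed ketal stereocentres make the two ring-fusion isomers diastereomers, so chromatography secures a single enantiomeric series whatever the selectivity. The isomer with the ring fusion of 14, the cyclobutanone ketal F5, is hydrolysed with aq. HCl–THF and rejoins the route at 15.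

Step 2. The allylsilane may be protodesilylated, the triene may be protonated or cyclised by the strong Lewis acid, and the new double bond may migrate into conjugation with the ketone. Fallback, from allylsilane 4 back to keto ester 6: Hosomi–Sakurai allylation of methyl 5-oxopentanoate with BF3·OEt2 in CH2Cl2 at −78 °C, a much milder activation, should give the racemic hydroxy ester F6. It is oxidised at once (before it lactonises) with Dess–Martin periodinane and NaHCO3, so the β,γ-unsaturated ketone forms under buffered, non-acidic conditions.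

Step 8. Dehydrogenation may stay incomplete at the temperature the polyene tolerates, and the allylic and doubly allylic positions of the side chain may be oxidised. Fallback, from keto lactone 16 to target 17: LiN(SiMe3)2 and Me3SiCl in THF at −78 °C should deprotonate kinetically at the unhindered C6 methylene (not at C4 next to the quaternary carbon, nor at the less acidic lactone) and give the enol silane F7. Pd(OAc)2 in MeCN at rt (Saegusa–Ito oxidation) then delivers the enone.

Further compounds
F1 | step 6 | methyl 4-{(4R,5R)-4,5-dimethyl-2-[(4E,8E)-5,9,13-trimethyl-2-methylidenetetradeca-4,8,12-trien-1-yl]-1,3-dioxolan-2-yl}butanoate | CC(C)=CCC/C(C)=C/CC/C(C)=C/CC(=C)CC1(CCCC(=O)OC)O[C@H](C)[C@@H](C)O1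
F2 | step 6 | 4-{(4R,5R)-4,5-dimethyl-2-[(4E,8E)-5,9,13-trimethyl-2-methylidenetetradeca-4,8,12-trien-1-yl]-1,3-dioxolan-2-yl}butanoic acid | CC(C)=CCC/C(C)=C/CC/C(C)=C/CC(=C)CC1(CCCC(=O)O)O[C@H](C)[C@@H](C)O1
F3 | step 6 | 4-{(4R,5R)-4,5-dimethyl-2-[(4E,8E)-5,9,13-trimethyl-2-methylidenetetradeca-4,8,12-trien-1-yl]-1,3-dioxolan-2-yl}butanoyl chloride | CC(C)=CCC/C(C)=C/CC/C(C)=C/CC(=C)CC1(CCCC(=O)Cl)O[C@H](C)[C@@H](C)O1
F4 | step 6 | 4-{(4R,5R)-4,5-dimethyl-2-[(4E,8E)-5,9,13-trimethyl-2-methylidenetetradeca-4,8,12-trien-1-yl]-1,3-dioxolan-2-yl}but-1-en-1-one (ketene) | CC(C)=CCC/C(C)=C/CC/C(C)=C/CC(=C)CC1(CCC=C=O)O[C@H](C)[C@@H](C)O1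
F5 | step 6 | (1S,4'R,5'R,6R)-4',5'-dimethyl-1-[(2E,6E)-3,7,11-trimethyldodeca-2,6,10-trien-1-yl]spiro[bicyclo[4.2.0]octane-3,2'-[1,3]dioxolan]-7-one | CC(C)=CCC/C(C)=C/CC/C(C)=C/C[C@]12CC3(O[C@H](C)[C@@H](C)O3)CC[C@H]1C(=O)C2
F6 | step 2 | methyl (9E,13E)-5-hydroxy-10,14,18-trimethyl-7-methylidenenonadeca-9,13,17-trienoate (racemic) | CC(C)=CCC/C(C)=C/CC/C(C)=C/CC(=C)CC(O)CCCC(=O)OC
F7 | step 8 | (3aR,7aR)-3a-[(2E,6E)-3,7,11-trimethyldodeca-2,6,10-trien-1-yl]-5-(trimethylsilyloxy)-3a,4,7,7a-tetrahydro-1-benzofuran-2(3H)-one | CC(C)=CCC/C(C)=C/CC/C(C)=C/C[C@]12CC(O[Si](C)(C)C)=CC[C@H]1OC(=O)C2
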